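**Retrosynthetic overview**

- Ring A is a fully substituted phloroglucinol. Its carbons are numbered 1' to 6' as in the benzyl names used below (1' bridge CH2, 2' OH, 3' C‑methyl, 4' OH, 5' isobutyryl, 6' OH). The three 1,3,5‑oxygens can be delivered already differentiated: the one on carbon 4' from a ketene carbonyl, the one on 6' from an enol ether, the one on 2' from a siloxyalkyne. The route rests on this feature.
- Working backwards: the three O‑alkyl/O‑silyl bonds are cleaved last (steps 10–11). The acyl bond at carbon 5' comes from the ester of the 4'‑hydroxyl by Fries shift (steps 8–9). Bonds 3'–4', 1'–2' and 4'–5' of ring A come from benzannulation of 3‑ethoxycyclobutenone 12 with siloxyalkyne 16 (step 7).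
- Cyclobutenone 12 is cut at the bridge carbon into chromanone aldehyde 8 and cyclobutane‑1,3‑dione 9; siloxyalkyne 16 comes from ethyl acetate 13.
- Aldehyde 8 comes from 2,6‑dimethoxytoluene 1. This arene has only two of the three oxygens of ring B (the chromanone arene), so the oxygen that becomes the pyranone ring oxygen is introduced first by C–H borylation/oxidation, before annulation with 3‑methylbut‑2‑enoic acid 4.
- Ring order: the pyranone ring is closed first on the purchased benzene ring (step 2), the four‑membered ring is purchased, and carbocyclic ring A is formed last (step 7).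

Key step: step 7

Remark: the target has no stereocentre, so no stereocontrol is needed. Cyclobutane‑1,3‑dione 9 is taken as the purchased compound, which exists as its enol (3‑hydroxycyclobut‑2‑en‑1‑one) and is stored cold.

**Route**

Step 1
Reactants: 1 2,6-dimethoxytoluene
Product: 3 3,5-dimethoxy-4-methylphenol, via arylboronate 2 (not isolated)
Conditions: [Ir(OMe)(cod)]2 (cat.), 4,4'-di-tert-butyl-2,2'-bipyridine (cat.), B2pin2, THF, 80 °C; then Oxone (2KHSO5·KHSO4·K2SO4), acetone/H2O, rt
Reagents that add atoms: Oxone (potassium peroxymonosulfate), [K+].[O-]S(=O)(=O)OO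
Why: Iridium-catalysed C–H borylation is governed by sterics and should take place at position 4, the only ring C–H with no ortho substituent, and the C–B bond is then oxidised in the same flask to the phenol (one-pot C–H borylation/oxidation), which supplies the third ring-B oxygen that the purchased arene lacks.

Step 2
Reactants: 3 3,5-dimethoxy-4-methylphenol; 4 3-methylbut-2-enoic acid
Product: 6 5,7-dimethoxy-2,2,6-trimethylchroman-4-one, via hydroxyaryl enone 5 (not isolated)
Conditions: P2O5/MeSO3H (Eaton's reagent), 70 °C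
Reagents that add atoms: none
Why: Friedel–Crafts acylation ortho to the only free hydroxyl (the two ortho sites are equivalent by symmetry) gives enone 5, and 6-endo oxa-Michael addition of that hydroxyl closes the pyranone ring, so the ring oxygen and the 6-position of the methyl group are fixed without a regiochemical choice.

Step 3
Reactants: 6 5,7-dimethoxy-2,2,6-trimethylchroman-4-one
Product: 8 5,7-dimethoxy-2,2,6-trimethyl-4-oxochroman-8-carbaldehyde, via chloro ether 7 (not isolated)
Conditions: Cl2CHOMe, TiCl4, CH2Cl2, −20 to 0 °C; then H2O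
Reagents that add atoms: dichloromethyl methyl ether, COC(Cl)Cl; water, O
Why: Rieche formylation (Friedel–Crafts reaction with the chloromethoxycarbenium ion) should go to position 8, the only aromatic C–H left, which is ortho to two ether oxygens and para to the third, and chloro ether 7 is hydrolysed to the aldehyde on work-up.

Step 4
Reactants: 8 5,7-dimethoxy-2,2,6-trimethyl-4-oxochroman-8-carbaldehyde; 9 cyclobutane-1,3-dione
Product: 11 3-hydroxy-2-[(5,7-dimethoxy-2,2,6-trimethyl-4-oxochroman-8-yl)methyl]cyclobut-2-en-1-one, via alkylidene dione 10 (not isolated)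
Conditions: Hantzsch ester (diethyl 2,6-dimethyl-1,4-dihydropyridine-3,5-dicarboxylate), L-proline (cat.), CH2Cl2, rt
Reagents that add atoms: none
Why: Amine-catalysed Knoevenagel condensation of the strongly acidic cyclic 1,3-dione (held largely as its enolate, which shields the strained ring from nucleophilic opening) with the aldehyde gives the electrophilic alkylidene dione 10, which is reduced at once by hydride transfer from the Hantzsch ester (organocatalytic three-component reductive alkylation of a cyclic 1,3-dione), leaving the less electrophilic chromanone ketone untouched.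

Step 5
Reactants: 11 3-hydroxy-2-[(5,7-dimethoxy-2,2,6-trimethyl-4-oxochroman-8-yl)methyl]cyclobut-2-en-1-one
Product: 12 2-[(5,7-dimethoxy-2,2,6-trimethyl-4-oxochroman-8-yl)methyl]-3-ethoxycyclobut-2-en-1-one
Conditions: Et3OBF4, iPr2NEt, CH2Cl2, 0 °C
Reagents that add atoms: triethyloxonium tetrafluoroborate, CC[O+](CC)CC.F[B-](F)(F)F
Why: The enol is a vinylogous carboxylic acid, and its ammonium enolate is ethylated on oxygen by the hard Meerwein salt (Meerwein O-alkylation); as the two oxygens of the 2-substituted dione are equivalent, a single enol ether can form.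

Step 6
Reactants: 13 ethyl acetate
Product: 16 triisopropyl(prop-1-yn-1-yloxy)silane, via lithium dibromoenolate 14 (not isolated), via lithium ynolate 15 (not isolated)
Conditions: CH2Br2, LiTMP (lithium 2,2,6,6-tetramethylpiperidide), THF, −78 °C; LiN(SiMe3)2; n-BuLi, −78 °C to rt; then iPr3SiCl, −78 to 0 °C
Reagents that add atoms: dibromomethane, BrCBr; chlorotriisopropylsilane, CC(C)[Si](Cl)(C(C)C)C(C)C
Why: Kowalski ynolate formation: LiCHBr2 adds to the ester, the resulting dibromo ketone is held as enolate 14, bromine–lithium exchange triggers 1,2-migration of the methyl group with loss of LiBr to give ynolate 15, and the bulky silyl chloride traps it on oxygen.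

Step 7
Reactants: 12 2-[(5,7-dimethoxy-2,2,6-trimethyl-4-oxochroman-8-yl)methyl]-3-ethoxycyclobut-2-en-1-one; 16 triisopropyl(prop-1-yn-1-yloxy)silane
Product: 21 8-[6-ethoxy-4-hydroxy-3-methyl-2-(triisopropylsilyloxy)benzyl]-5,7-dimethoxy-2,2,6-trimethylchroman-4-one, via vinylketene 17 (not isolated), via vinylcyclobutenone 18 (not isolated), via dienylketene 19 (not isolated), via cyclohexadienone 20 (not isolated)
Conditions: 16 (2 equiv), toluene, 120 °C, sealed tube
Reagents that add atoms: none
Why: Proposed new method: heating should open the strained cyclobutenone 12 by 4π-electrocyclic ring opening to vinylketene 17, whose electrophilic carbonyl carbon bonds to the nucleophilic methyl-bearing carbon of siloxyalkyne 16 and whose α-carbon bonds to the silyloxy carbon in a [2+2] cycloaddition (bonds 3'–4' and 1'–2') to give vinylcyclobutenone 18. A second 4π opening gives dienylketene 19, which closes carbocyclic ring A by thermal disrotatory 6π-electrocyclisation (bond 4'–5') to cyclohexadienone 20 and tautomerises to phenol 21. The closest known reaction type is the Danheiser benzannulation of 3-alkyl- and 3-aryl-cyclobutenones with triisopropylsiloxyalkynes to resorcinol monosilyl ethers; what is new is the 2-alkyl-3-alkoxycyclobutenone, whose vinylogous-ester conjugation is lost on ring opening, so a higher temperature than usual and an excess of the thermally robust triisopropylsilyl ynol ether are planned. No stereocentre results, because the quaternary carbon of 18 becomes trigonal in 19. The selectivity needed is the regiochemistry of the ketene–alkyne [2+2] step, secured by the polarisation of the siloxyalkyne (the oxygen lone pair makes the methyl-bearing carbon nucleophilic) against the ketene carbonyl carbon, so that the methyl group ends ortho to the new hydroxyl and the silyloxy group beside the bridge carbon. The three ring-A oxygens thus emerge as free hydroxyl (on carbon 4'), ethyl ether (on 6') and silyl ether (on 2'), and the single ring-A C–H (carbon 5') lies ortho to the free hydroxyl.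

Step 8
Reactants: 21 8-[6-ethoxy-4-hydroxy-3-methyl-2-(triisopropylsilyloxy)benzyl]-5,7-dimethoxy-2,2,6-trimethylchroman-4-one; 22 2-methylpropanoyl chloride (isobutyryl chloride)
Product: 23 5-ethoxy-2-methyl-4-[(5,7-dimethoxy-2,2,6-trimethyl-4-oxochroman-8-yl)methyl]-3-(triisopropylsilyloxy)phenyl 2-methylpropanoate
Conditions: Et3N, DMAP (cat.), CH2Cl2, 0 °C to rt
Reagents that add atoms: none
Why: Acyl transfer catalysed by DMAP esterifies the only free hydroxyl (on carbon 4' of ring A), which has one unhindered ortho position; the silyl and alkyl ethers and the chromanone ketone are inert.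

Step 9
Reactants: 23 5-ethoxy-2-methyl-4-[(5,7-dimethoxy-2,2,6-trimethyl-4-oxochroman-8-yl)methyl]-3-(triisopropylsilyloxy)phenyl 2-methylpropanoate
Product: 24 8-[6-ethoxy-4-hydroxy-3-methyl-5-(2-methylpropanoyl)-2-(triisopropylsilyloxy)benzyl]-5,7-dimethoxy-2,2,6-trimethylchroman-4-one
Conditions: TiCl4, CH2Cl2, −20 °C to rt; aqueous work-up
Reagents that add atoms: none
Why: Lewis-acid Fries rearrangement: the acylium ion released from the titanium phenoxide can only return to carbon 5', the single unsubstituted carbon of ring A and ortho to the phenoxide, since ring B is fully substituted and deactivated by its complexed ketone.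

Step 10
Reactants: 24 8-[6-ethoxy-4-hydroxy-3-methyl-5-(2-methylpropanoyl)-2-(triisopropylsilyloxy)benzyl]-5,7-dimethoxy-2,2,6-trimethylchroman-4-one
Product: 25 8-[6-ethoxy-2,4-dihydroxy-3-methyl-5-(2-methylpropanoyl)benzyl]-5,7-dimethoxy-2,2,6-trimethylchroman-4-one
Conditions: Bu4NF, AcOH, THF, 0 °C to rt
Reagents that add atoms: none
Why: Fluoride-induced cleavage of the aryl silyl ether (driven by Si–F bond formation), buffered with acetic acid so that the chromanone and the bridge are not exposed to free phenoxide.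

Step 11
Reactants: 25 8-[6-ethoxy-2,4-dihydroxy-3-methyl-5-(2-methylpropanoyl)benzyl]-5,7-dimethoxy-2,2,6-trimethylchroman-4-one
Product: 26 5,7-dihydroxy-2,2,6-trimethyl-8-[2,4,6-trihydroxy-3-methyl-5-(2-methylpropanoyl)benzyl]chroman-4-one
Conditions: BBr3 (excess), CH2Cl2, −78 °C to rt; then H2O
Reagents that add atoms: none
Why: Lewis-acid ether cleavage with BBr3 removes the two methyl ethers and the ethyl ether (those ortho to a carbonyl assisted by chelation, the 7-methoxy group twisted out of plane by its two ortho substituents), and hydrolysis of the aryl borates releases the achiral target.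

**Compound list**

1 | 2,6-dimethoxytoluene | Cc1c(OC)cccc1OC | starting material
2 | 2-(3,5-dimethoxy-4-methylphenyl)-4,4,5,5-tetramethyl-1,3,2-dioxaborolane (arylboronate, formed in the flask) | Cc1c(OC)cc(cc1OC)B1OC(C)(C)C(C)(C)O1 | intermediate
3 | 3,5-dimethoxy-4-methylphenol | Cc1c(OC)cc(O)cc1OC | intermediate
4 | 3-methylbut-2-enoic acid | CC(C)=CC(=O)O | starting material
5 | 1-(6-hydroxy-2,4-dimethoxy-3-methylphenyl)-3-methylbut-2-en-1-one (hydroxyaryl enone, formed in the flask) | CC(C)=CC(=O)c1c(O)cc(OC)c(C)c1OC | intermediate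
6 | 5,7-dimethoxy-2,2,6-trimethylchroman-4-one | COc1cc2OC(C)(C)CC(=O)c2c(OC)c1C | intermediate
7 | 8-[chloro(methoxy)methyl]-5,7-dimethoxy-2,2,6-trimethylchroman-4-one (racemic chloro ether, formed in the flask) | COC(Cl)c1c(OC)c(C)c(OC)c2c1OC(C)(C)CC2=O | intermediate
8 | 5,7-dimethoxy-2,2,6-trimethyl-4-oxochroman-8-carbaldehyde | O=Cc1c(OC)c(C)c(OC)c2c1OC(C)(C)CC2=O | intermediate
9 | cyclobutane-1,3-dione | O=C1CC(=O)C1 | starting material
10 | 2-[(5,7-dimethoxy-2,2,6-trimethyl-4-oxochroman-8-yl)methylidene]cyclobutane-1,3-dione (alkylidene dione, formed in the flask) | O=C1CC(=O)C1=Cc1c(OC)c(C)c(OC)c2c1OC(C)(C)CC2=O | intermediate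
11 | 3-hydroxy-2-[(5,7-dimethoxy-2,2,6-trimethyl-4-oxochroman-8-yl)methyl]cyclobut-2-en-1-one | O=C1CC(O)=C1Cc1c(OC)c(C)c(OC)c2c1OC(C)(C)CC2=O | intermediate
12 | 2-[(5,7-dimethoxy-2,2,6-trimethyl-4-oxochroman-8-yl)methyl]-3-ethoxycyclobut-2-en-1-one | CCOC1=C(Cc2c(OC)c(C)c(OC)c3c2OC(C)(C)CC3=O)C(=O)C1 | intermediate
13 | ethyl acetate | CCOC(C)=O | starting material
14 | lithium 1,1-dibromoprop-1-en-2-olate (formed in the flask) | [Li+].[O-]C(C)=C(Br)Br | intermediate
15 | lithium prop-1-yn-1-olate (formed in the flask) | [Li+].[O-]C#CC | intermediate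
16 | triisopropyl(prop-1-yn-1-yloxy)silane | CC#CO[Si](C(C)C)(C(C)C)C(C)C | intermediate
17 | 3-ethoxy-2-[(5,7-dimethoxy-2,2,6-trimethyl-4-oxochroman-8-yl)methyl]buta-1,3-dien-1-one (vinylketene, formed in the flask) | C=C(OCC)C(Cc1c(OC)c(C)c(OC)c2c1OC(C)(C)CC2=O)=C=O | intermediate
18 | 4-(1-ethoxyvinyl)-2-methyl-4-[(5,7-dimethoxy-2,2,6-trimethyl-4-oxochroman-8-yl)methyl]-3-(triisopropylsilyloxy)cyclobut-2-en-1-one (racemic, formed in the flask) | C=C(OCC)C1(Cc2c(OC)c(C)c(OC)c3c2OC(C)(C)CC3=O)C(=O)C(C)=C1O[Si](C(C)C)(C(C)C)C(C)C | intermediate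
19 | (3E)-5-ethoxy-2-methyl-4-[(5,7-dimethoxy-2,2,6-trimethyl-4-oxochroman-8-yl)methyl]-3-(triisopropylsilyloxy)hexa-1,3,5-trien-1-one (dienylketene with ketenyl and ethoxyvinyl groups cis, formed in the flask) | C=C(OCC)/C(Cc1c(OC)c(C)c(OC)c2c1OC(C)(C)CC2=O)=C(\C(C)=C=O)O[Si](C(C)C)(C(C)C)C(C)C | intermediate
20 | 5-ethoxy-2-methyl-4-[(5,7-dimethoxy-2,2,6-trimethyl-4-oxochroman-8-yl)methyl]-3-(triisopropylsilyloxy)cyclohexa-2,4-dien-1-one (formed in the flask) | CCOC1=C(Cc2c(OC)c(C)c(OC)c3c2OC(C)(C)CC3=O)C(O[Si](C(C)C)(C(C)C)C(C)C)=C(C)C(=O)C1 | intermediate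
21 | 8-[6-ethoxy-4-hydroxy-3-methyl-2-(triisopropylsilyloxy)benzyl]-5,7-dimethoxy-2,2,6-trimethylchroman-4-one | CCOc1cc(O)c(C)c(O[Si](C(C)C)(C(C)C)C(C)C)c1Cc1c(OC)c(C)c(OC)c2c1OC(C)(C)CC2=O | intermediate
22 | 2-methylpropanoyl chloride (isobutyryl chloride) | CC(C)C(Cl)=O | starting material
23 | 5-ethoxy-2-methyl-4-[(5,7-dimethoxy-2,2,6-trimethyl-4-oxochroman-8-yl)methyl]-3-(triisopropylsilyloxy)phenyl 2-methylpropanoate | CCOc1cc(OC(=O)C(C)C)c(C)c(O[Si](C(C)C)(C(C)C)C(C)C)c1Cc1c(OC)c(C)c(OC)c2c1OC(C)(C)CC2=O | intermediate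
24 | 8-[6-ethoxy-4-hydroxy-3-methyl-5-(2-methylpropanoyl)-2-(triisopropylsilyloxy)benzyl]-5,7-dimethoxy-2,2,6-trimethylchroman-4-one | CCOc1c(C(=O)C(C)C)c(O)c(C)c(O[Si](C(C)C)(C(C)C)C(C)C)c1Cc1c(OC)c(C)c(OC)c2c1OC(C)(C)CC2=O | intermediate
25 | 8-[6-ethoxy-2,4-dihydroxy-3-methyl-5-(2-methylpropanoyl)benzyl]-5,7-dimethoxy-2,2,6-trimethylchroman-4-one | CCOc1c(C(=O)C(C)C)c(O)c(C)c(O)c1Cc1c(OC)c(C)c(OC)c2c1OC(C)(C)CC2=O | intermediate
26 | 5,7-dihydroxy-2,2,6-trimethyl-8-[2,4,6-trihydroxy-3-methyl-5-(2-methylpropanoyl)benzyl]chroman-4-one (CNP0186856.0) | Cc1c(O)c(Cc2c(O)c(C)c(O)c3c2OC(C)(C)CC3=O)c(O)c(C(=O)C(C)C)c1O | target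

**Step count and risks**

Total step count: 11. Longest linear sequence: 10 steps (steps 1–5 and 7–11); step 6 is a one-step side branch.

Steps most likely to fail:

1. Step 7 (proposed new method). The first ring opening of the donor-stabilised cyclobutenone may need a temperature at which the siloxyalkyne rearranges by 1,3-silyl shift to a silylketene. The vinylketene may also be consumed by dimerisation, or by acylating the product phenol, faster than the alkyne intercepts it. The fallback uses known chemistry and replaces the benzannulation by the classical union of two preformed rings through the bridge carbon. It sets out from aldehyde 8, which NaBH4 (MeOH/CH2Cl2, 0 °C) should reduce chemoselectively to 8-(hydroxymethyl)-5,7-dimethoxy-2,2,6-trimethylchroman-4-one F1. Separately, purchased 2,4,6-trihydroxytoluene is C-acylated with isobutyryl chloride 22 (AlCl3, PhNO2, Friedel–Crafts acylation) to 1-(2,4,6-trihydroxy-3-methylphenyl)-2-methylpropan-1-one F2. Acid-catalysed Friedel–Crafts benzylation (p-toluenesulfonic acid cat., dioxane) of the single free ring carbon of F2 by the benzylic cation from F1 should give 8-[2,4,6-trihydroxy-3-methyl-5-(2-methylpropanoyl)benzyl]-5,7-dimethoxy-2,2,6-trimethylchroman-4-one F3. BBr3 (CH2Cl2, −78 °C to rt) then cleaves the two methyl ethers, so the fallback comes back to the route at target 26.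

2. Step 4. Slow Knoevenagel condensation at the hindered, electron-rich di-ortho-alkoxy aldehyde may allow the strained four-membered dione to be consumed by amine-induced ring opening or self-condensation, and a second dione may add to the alkylidene intermediate before hydride transfer. The fallback sets out from aldehyde 8 and comes back at dione 11 by way of ketene–ynol ether chemistry. The same reductive alkylation is run with Meldrum's acid (Hantzsch ester, L-proline, EtOH), which via 5-[(5,7-dimethoxy-2,2,6-trimethyl-4-oxochroman-8-yl)methylidene]-2,2-dimethyl-1,3-dioxane-4,6-dione F4 (not isolated) gives 5-[(5,7-dimethoxy-2,2,6-trimethyl-4-oxochroman-8-yl)methyl]-2,2-dimethyl-1,3-dioxane-4,6-dione F5. Heating in pyridine/H2O brings about hydrolysis and decarboxylation to 3-(5,7-dimethoxy-2,2,6-trimethyl-4-oxochroman-8-yl)propanoic acid F6. (COCl)2 with catalytic DMF gives 3-(5,7-dimethoxy-2,2,6-trimethyl-4-oxochroman-8-yl)propanoyl chloride F7. Slow addition of F7 to Et3N and ethoxyacetylene generates 3-(5,7-dimethoxy-2,2,6-trimethyl-4-oxochroman-8-yl)prop-1-en-1-one F8 (the ketene, not isolated), which undergoes [2+2] cycloaddition to racemic 3-ethoxy-4-[(5,7-dimethoxy-2,2,6-trimethyl-4-oxochroman-8-yl)methyl]cyclobut-2-en-1-one F9. Dilute aqueous HCl in THF hydrolyses the enol ether to the 2-substituted cyclobutane-1,3-dione, which is compound 11.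

3. Step 9. The Lewis acid meets a bridge-bearing ring A that carries three oxygen donors and no acceptor, so ipso attack by a proton or the acylium ion at the bridge-bearing carbon 1' may cut the bridge C–C bond, and the silyl ether may be lost before the acyl shift is complete. The fallback avoids acid and the ester altogether: it sets out from phenol 21 and comes back at ketone 24. Magnesium-mediated ortho-formylation (Casnati–Skattebøl conditions: MgCl2, Et3N, paraformaldehyde, MeCN, reflux) should give 5-[(5,7-dimethoxy-2,2,6-trimethyl-4-oxochroman-8-yl)methyl]-6-ethoxy-2-hydroxy-3-methyl-4-(triisopropylsilyloxy)benzaldehyde F10. Addition of iPrMgCl (2.2 equiv, THF, −78 °C), at which temperature the aldehyde should react ahead of the hindered chromanone ketone, gives racemic 8-[6-ethoxy-4-hydroxy-5-(1-hydroxy-2-methylpropyl)-3-methyl-2-(triisopropylsilyloxy)benzyl]-5,7-dimethoxy-2,2,6-trimethylchroman-4-one F11. Oxidation of the benzylic alcohol with MnO2 (CH2Cl2, rt) gives ketone 24.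

**Further compounds**

F1 | step 7 | 8-(hydroxymethyl)-5,7-dimethoxy-2,2,6-trimethylchroman-4-one | OCc1c(OC)c(C)c(OC)c2c1OC(C)(C)CC2=O
F2 | step 7 | 1-(2,4,6-trihydroxy-3-methylphenyl)-2-methylpropan-1-one | Cc1c(O)cc(O)c(C(=O)C(C)C)c1O
F3 | step 7 | 8-[2,4,6-trihydroxy-3-methyl-5-(2-methylpropanoyl)benzyl]-5,7-dimethoxy-2,2,6-trimethylchroman-4-one | Cc1c(O)c(Cc2c(OC)c(C)c(OC)c3c2OC(C)(C)CC3=O)c(O)c(C(=O)C(C)C)c1O
F4 | step 4 | 5-[(5,7-dimethoxy-2,2,6-trimethyl-4-oxochroman-8-yl)methylidene]-2,2-dimethyl-1,3-dioxane-4,6-dione | CC1(C)OC(=O)C(=Cc2c(OC)c(C)c(OC)c3c2OC(C)(C)CC3=O)C(=O)O1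
F5 | step 4 | 5-[(5,7-dimethoxy-2,2,6-trimethyl-4-oxochroman-8-yl)methyl]-2,2-dimethyl-1,3-dioxane-4,6-dione | CC1(C)OC(=O)C(Cc2c(OC)c(C)c(OC)c3c2OC(C)(C)CC3=O)C(=O)O1
F6 | step 4 | 3-(5,7-dimethoxy-2,2,6-trimethyl-4-oxochroman-8-yl)propanoic acid | OC(=O)CCc1c(OC)c(C)c(OC)c2c1OC(C)(C)CC2=O
F7 | step 4 | 3-(5,7-dimethoxy-2,2,6-trimethyl-4-oxochroman-8-yl)propanoyl chloride | ClC(=O)CCc1c(OC)c(C)c(OC)c2c1OC(C)(C)CC2=O
F8 | step 4 | 3-(5,7-dimethoxy-2,2,6-trimethyl-4-oxochroman-8-yl)prop-1-en-1-one | O=C=CCc1c(OC)c(C)c(OC)c2c1OC(C)(C)CC2=O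
F9 | step 4 | 3-ethoxy-4-[(5,7-dimethoxy-2,2,6-trimethyl-4-oxochroman-8-yl)methyl]cyclobut-2-en-1-one (racemic) | CCOC1=CC(=O)C1Cc1c(OC)c(C)c(OC)c2c1OC(C)(C)CC2=O
F10 | step 9 | 5-[(5,7-dimethoxy-2,2,6-trimethyl-4-oxochroman-8-yl)methyl]-6-ethoxy-2-hydroxy-3-methyl-4-(triisopropylsilyloxy)benzaldehyde | CCOc1c(C=O)c(O)c(C)c(O[Si](C(C)C)(C(C)C)C(C)C)c1Cc1c(OC)c(C)c(OC)c2c1OC(C)(C)CC2=O
F11 | step 9 | 8-[6-ethoxy-4-hydroxy-5-(1-hydroxy-2-methylpropyl)-3-methyl-2-(triisopropylsilyloxy)benzyl]-5,7-dimethoxy-2,2,6-trimethylchroman-4-one (racemic) | CCOc1c(C(O)C(C)C)c(O)c(C)c(O[Si](C(C)C)(C(C)C)C(C)C)c1Cc1c(OC)c(C)c(OC)c2c1OC(C)(C)CC2=O
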